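(The readings are simulated on assumed constants; noise was put on by code.)

A small charge of catalyst, 0.750 mM in Tuesday's, is the yardstick here: each earlier run's early gain in open intermediate plus target is rescaled to that [catalyst] and told as a pseudo-first-order constant.

| setting | summer | spring | autumn | Tuesday's | Saturday's | Sunday's | Friday's |
|---|---|---|---|---|---|---|---|
| substrate | 0.025 M | 0.038 M | 0.050 M | 0.050 M | 0.050 M | 0.050 M | 0.050 M |
| reagent | 0.80 equiv | 0.80 equiv | 0.80 equiv | 0.800 equiv | 0.800 equiv | 0.800 equiv | 0.800 equiv |
| capture agent | 1 mM | 1 mM | 1 mM | 1.00 mM | 1.00 mM | 1.00 mM | 1.00 mM |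
| catalyst | 1.5 mol% | 1.5 mol% | 2.2 mol% | 1.5 mol% | 1.5 mol% | 1.5 mol% | 1.5 mol% |
| temperature | 60 °C | 82 °C | 60 °C | 70 °C | 90 °C |  | 50 °C |
| remark | run made earlier | run made earlier | run made earlier |  |  | at 50 °C until 1.5 h, from then on at 90 °C |  |
| time |  |  |  | 5.0 h | 5.0 h | 5.0 h | 5.0 h |

- summer (time / h: open intermediate / %, target / %): 0.500: 3, 0; 1.50: 3, 0; 3.00: 10, 1; 5.00: 11, 0; 6.00: 14, 3
- spring (time / min: open intermediate / %, target / %): 12.0: 5, 0; 30.0: 10, 1; 60.0: 10, 1; 90.0: 11, 3; 120: 14, 2
- autumn (time / h: open intermediate / %, target / %): 1.33: 10, 2; 2.50: 14, 8; 4.00: 19, 10; 5.00: 15, 11; 6.00: 18, 16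

(readings scatter by 2 percentage points)



1. the flask that comes out highest in amount of open intermediate, in percent of the substrate charged, or "all alike" when all lie within 1.5 percentage points (Tuesday's / Saturday's / Sunday's / Friday's / all alike)
2. open intermediate at the end, in percent of the substrate charged, Tuesday's
3. open intermediate at the end, in percent of the substrate charged, Saturday's
4. open intermediate at the end, in percent of the substrate charged, Sunday's
5. open intermediate at the end, in percent of the substrate charged, Friday's

Two ways give that constant at 60 °C. The summer run gives 0.0567 h⁻¹ and the autumn run 0.0615 h⁻¹, from different [substrate], [catalyst] and times. They agree within the scatter of 2 percentage points per reading, so the scaling with [catalyst] is trusted. The spring run gives 0.289 h⁻¹ at 82 °C. But its early line, carried to 120 min, promises 44.0 %, and the readings show 16.0 %. The line cheats there.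

The late readings give the other end, read here as a ceiling on [open intermediate]/[substrate]: 0.167 in the spring run, lower than the 0.273 of the autumn run, which is still rising. Taking logarithms as straight in temperature between the autumn and spring runs, Tuesday's gets a constant of 0.124 h⁻¹ and a ratio of 0.218, so its ceiling is 17.9 % of the substrate charged.

The two ends join at the filling time, the ceiling divided by the early constant: 1.44 h. Tuesday's should bend past that time, and the bend is what to watch. This reckoning curves the line into the ceiling and gives Tuesday's 17.3 %.

Saturday's, with a constant of 0.508 h⁻¹ and a ceiling of 12.2 %, has a filling time of 0.241 h, and its run lasts far longer than that, so this reckoning puts Saturday's at the ceiling by the end. Sunday's has far longer than that after the change, so it takes the same figure. Friday's stays on its line, with 15.2 % for open intermediate plus target together. Tuesday's therefore stands higher than these.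

The forecast names Tuesday's, with 21 % for Tuesday's, 11 % for Saturday's, 13 % for Sunday's and 10 % for Friday's: “Tuesday's, at moderate temperature, comes out highest”. On Tuesday's it lies higher than this reckoning, by 3.7 points.

Tuesday's comes out highest at 18.0 %, with Saturday's at 11.9 %, Sunday's at 11.9 % and Friday's at 11.0 %.

    substrate + catalyst ⇌ catalyst + open intermediate (K = 0.360, k = 160 L mol⁻¹ h⁻¹, Ea = 58.0 kJ mol⁻¹, ΔH = −43.0 kJ mol⁻¹)
    reagent + catalyst + open intermediate → catalyst + target (k = 15000 L² mol⁻² h⁻¹, Ea = 50.0 kJ mol⁻¹)
    open intermediate + capture agent → trapped intermediate (k = 8.60 L mol⁻¹ h⁻¹, Ea = 89.0 kJ mol⁻¹)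
    2 reagent → self-condensation product (k = 7.50 L mol⁻¹ h⁻¹, Ea = 83.0 kJ mol⁻¹)
    (constants at 70 °C)

Tuesday's answer has moved by 5 points at 2.12 h, which is 1.47 filling times. A neighbour of Tuesday's charged with 0.013 M of substrate, at the same equivalents, loadings and time, holds less catalyst by a factor of 3.85. Its filling time is therefore 5.54 h, longer than the run, and the join gives 10.6 %. That neighbour ends at 11.0 %.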